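Ring B (the saturated ring, carotenoid atoms C1'–C6') is traced back to a 4-hydroxycyclohexanone in which C6', the later alkylidene carbon, is a ketone. The C3' carbinol and this carbonyl are 1,4-related across the quaternary gem-dimethyl carbon C1', a homoaldol retron, so the ring is closed at C2'–C3' by adding a ketone zinc homoenolate to a tethered aldehyde. The precursor is an acyclic 2,2-dimethylcyclopropanol whose side chain carries the aldehyde and the C5' carbinol centre from (R)-lactic acid; one operation opens the three-membered ring, closes the six-membered ring and sets C3'. Formyl-olefination, Wittig and two Horner–Wadsworth–Emmons reactions then build the retro-polyene.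

Key step: step 7

Remark: carotenoid numbering is used (ring A with the C4=C5 bond holds C1–C6, ring B with the two hydroxyls holds C1'–C6'); polyenes are handled under argon in dim light, and the all-E compounds are the isomers carried on after chromatography.

Step 1
Reactants: 1 (R)-lactic acid; 2 pivalaldehyde
Product: 3 (2R,5R)-2-tert-butyl-5-methyl-1,3-dioxolan-4-one
Conditions: TsOH·H2O (cat.), H2SO4 (cat.), pentane, reflux, water separator; crystallisation of the cis isomer from Et2O–pentane at −78 °C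
Reagents that add atoms: none
Why: Acid-catalysed acetalisation of the α-hydroxy acid (dioxolanone formation) under thermodynamic control should set the new acetal centre C2 cis to the C5 methyl group, and the cis isomer is purified by crystallisation.

Step 2
Reactants: 3 (2R,5R)-2-tert-butyl-5-methyl-1,3-dioxolan-4-one; 4 allyl bromide
Product: 5 (2R,5S)-2-tert-butyl-5-methyl-5-(prop-2-en-1-yl)-1,3-dioxolan-4-one
Conditions: LiN(iPr)2, THF, −78 °C; then 4, −78 → −30 °C
Reagents that add atoms: none
Why: Enolate alkylation with self-regeneration of the stereocentre: the planar lithium enolate should be allylated on the face opposite the tert-butyl group, so the acetal centre sets the new quaternary centre (5S) with overall retention.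

Step 3
Reactants: 5 (2R,5S)-2-tert-butyl-5-methyl-5-(prop-2-en-1-yl)-1,3-dioxolan-4-one
Product: 6 (4S)-4-hydroxy-2,4-dimethylhept-6-en-3-one
Conditions: i-PrLi (1.3 equiv), Et2O–pentane, −78 °C; then 1 M HCl, THF, 0 °C
Reagents that add atoms: isopropyllithium CC(C)[Li]
Why: Addition of the organolithium to the lactone carbonyl (nucleophilic acyl substitution) should stop at the lithium hemiketal, which collapses on acidic work-up to the α-hydroxy ketone and pivalaldehyde; the ketone is shielded on both sides and no stereocentre is touched.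

Step 4
Reactants: 6 (4S)-4-hydroxy-2,4-dimethylhept-6-en-3-one
Product: 7 triethyl{[(4S)-2,4-dimethyl-3-[(trimethylsilyl)oxy]hepta-2,6-dien-4-yl]oxy}silane
Conditions: Et3SiOTf, 2,6-lutidine, CH2Cl2, −78 → 0 °C; then Me3SiOTf, Et3N, 0 → 25 °C
Reagents that add atoms: triethylsilyl triflate CC[Si](CC)(CC)OS(=O)(=O)C(F)(F)F; trimethylsilyl triflate C[Si](C)(C)OS(=O)(=O)C(F)(F)F
Why: O-Silylation of the tertiary alcohol followed by soft enolisation (silyl triflate and amine) should give the silyl enol ether regiospecifically, because the isopropyl methine is the only α-hydrogen.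

Step 5
Reactants: 7 triethyl{[(4S)-2,4-dimethyl-3-[(trimethylsilyl)oxy]hepta-2,6-dien-4-yl]oxy}silane
Product: 9 2,2-dimethyl-1-{(2S)-2-[(triethylsilyl)oxy]pent-4-en-2-yl}cyclopropan-1-ol (both C1 epimers), via siloxycyclopropane 8 (not isolated)
Conditions: Et2Zn, CH2I2, CH2Cl2, 0 → 25 °C; then K2CO3, MeOH, 0 °C
Reagents that add atoms: diiodomethane ICI
Why: Simmons–Smith cyclopropanation (Furukawa modification) should be chemoselective for the electron-rich silyl enol ether over the monosubstituted alkene, and mild methanolysis frees the cyclopropanol while the triethylsilyl ether stays; the new cyclopropane centre forms without control and is destroyed in step 7.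

Step 6
Reactants: 9 2,2-dimethyl-1-{(2S)-2-[(triethylsilyl)oxy]pent-4-en-2-yl}cyclopropan-1-ol
Product: 10 (3S)-3-(1-hydroxy-2,2-dimethylcyclopropyl)-3-[(triethylsilyl)oxy]butanal (in equilibrium with its five-membered lactol)
Conditions: O3, CH2Cl2, −78 °C (Sudan Red 7B end point); PPh3, −78 → 25 °C
Reagents that add atoms: ozone [O-][O+]=O
Why: Ozonolysis with reductive work-up should cleave the only alkene to the aldehyde, which is stored as its lactol with the cyclopropanol hydroxyl; cyclopropane and silyl ether are inert to ozone at low temperature.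

Step 7
Reactants: 10 (3S)-3-(1-hydroxy-2,2-dimethylcyclopropyl)-3-[(triethylsilyl)oxy]butanal
Product: 12 (4R,6S)-4-hydroxy-2,2,6-trimethyl-6-[(triethylsilyl)oxy]cyclohexan-1-one, via zinc homoenolate 11 (not isolated)
Conditions: Et2Zn (1.5 equiv), DMSO–THF, 25 → 50 °C; aq. NH4Cl
Reagents that add atoms: none
Why: Proposed new method: Et2Zn deprotonates the cyclopropanol (freed from its lactol), the zinc cyclopropoxide opens at the less substituted ring bond to the primary β-zincio ketone 11 (driven by loss of ring strain and of the eclipsing between the gem-dimethyl group and the tertiary side chain), and the carbon–zinc bond adds to the tethered aldehyde; the closest known reactions are the Et2Zn-induced opening of cyclopropanols to ketone zinc homoenolates and the homo-Reformatsky addition of ester zinc homoenolates to aldehydes. The cyclohexanone ring closes in a 6-exo-trig mode by attack of C2' on the aldehyde carbon C3', helped by the gem-dimethyl (Thorpe–Ingold) effect. The new C3' centre is controlled by the C5' centre: in the chair transition state the C5' silyloxy group is axial (methyl equatorial, which avoids a syn-axial methyl–methyl contact with C1' and the dipole of an equatorial C–O next to the carbonyl), so the aldehyde oxygen takes the equatorial position away from both axial groups, cis to the C5' methyl and trans to the C5' oxygen (4R). The step needs transfer of the tethered alkyl group and not of ethyl, no enolisation and no β-elimination of the silyloxy group: intramolecular six-membered delivery, the quaternary C1' (no α-hydrogen on the homoenolate) and the low basicity of alkylzinc alkoxides should secure this, and the non-chelating triethylsilyl ether keeps the facial choice under steric control.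

Step 8
Reactants: 12 (4R,6S)-4-hydroxy-2,2,6-trimethyl-6-[(triethylsilyl)oxy]cyclohexan-1-one
Product: 13 (4R,6S)-4-{[tert-butyl(dimethyl)silyl]oxy}-2,2,6-trimethyl-6-[(triethylsilyl)oxy]cyclohexan-1-one
Conditions: TBSCl, imidazole, DMF, 25 °C
Reagents that add atoms: tert-butyldimethylsilyl chloride CC(C)(C)[Si](C)(C)Cl
Why: Silyl ether formation at the unhindered secondary alcohol should leave the ketone and the tertiary silyl ether untouched.

Step 9
Reactants: 13 (4R,6S)-4-{[tert-butyl(dimethyl)silyl]oxy}-2,2,6-trimethyl-6-[(triethylsilyl)oxy]cyclohexan-1-one; 14 (Z)-1-bromo-2-ethoxyethene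
Product: 16 (2E)-2-[(4R,6S)-4-{[tert-butyl(dimethyl)silyl]oxy}-2,2,6-trimethyl-6-[(triethylsilyl)oxy]cyclohexylidene]acetaldehyde, via carbinol 15 (not isolated)
Conditions: 14, n-BuLi, Et2O, −78 °C; CeCl3, THF, −78 °C; then 13, −78 → −20 °C; then 0.5 M HCl, THF, 0 °C
Reagents that add atoms: water O
Why: Two-carbon formyl-olefination: 1,2-addition of the small sp2 organocerium to the hindered ketone, then acid-induced allylic transposition and hydrolysis of the β-ethoxyvinyl carbinol should give the enal, with the alkylidene geometry set in the ionisation, where the ethoxy-bearing carbon should turn away from the C–O dipole of the silyloxy carbon and end syn to the gem-dimethyl carbon (E), any Z isomer being removed by chromatography.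

Step 10
Reactants: 16 (2E)-2-[(4R,6S)-4-{[tert-butyl(dimethyl)silyl]oxy}-2,2,6-trimethyl-6-[(triethylsilyl)oxy]cyclohexylidene]acetaldehyde; 17 2-(triphenylphosphoranylidene)propanal
Product: 18 (2E,4E)-4-[(4R,6S)-4-{[tert-butyl(dimethyl)silyl]oxy}-2,2,6-trimethyl-6-[(triethylsilyl)oxy]cyclohexylidene]-2-methylbut-2-enal
Conditions: toluene, 80 °C
Reagents that add atoms: none
Why: Wittig reaction of the stabilised formyl ylide with the enal should give the 2-methyl dienal with the new C8'=C9' bond E, as is usual for stabilised ylides; the silyl ethers are inert.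

Step 11
Reactants: 19 ketoisophorone (2,6,6-trimethylcyclohex-2-ene-1,4-dione)
Product: 20 (4S)-4-hydroxy-2,6,6-trimethylcyclohex-2-en-1-one
Conditions: RuCl(p-cymene)[(S,S)-TsDPEN] (1 mol%), i-PrOH, 25 °C
Reagents that add atoms: none
Why: Noyori-type asymmetric transfer hydrogenation should reduce only the unhindered C4 carbonyl (C1 is flanked by the gem-dimethyl and the methyl-bearing carbons), and the (S,S)-ligand is expected to give the (4S)-alcohol by analogy with aryl ketones, the enone π-system taking the place of the arene.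

Step 12
Reactants: 20 (4S)-4-hydroxy-2,6,6-trimethylcyclohex-2-en-1-one
Product: 21 (4S)-4-{[tert-butyl(dimethyl)silyl]oxy}-2,6,6-trimethylcyclohex-2-en-1-one
Conditions: TBSCl, imidazole, DMF, 25 °C
Reagents that add atoms: tert-butyldimethylsilyl chloride CC(C)(C)[Si](C)(C)Cl
Why: Silyl ether formation at the secondary allylic alcohol should proceed without touching the enone or the stereocentre.

Step 13
Reactants: 21 (4S)-4-{[tert-butyl(dimethyl)silyl]oxy}-2,6,6-trimethylcyclohex-2-en-1-one; 14 (Z)-1-bromo-2-ethoxyethene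
Product: 23 (2E)-2-[(4S)-4-{[tert-butyl(dimethyl)silyl]oxy}-2,6,6-trimethylcyclohex-2-en-1-ylidene]acetaldehyde, via carbinol 22 (not isolated)
Conditions: 14, n-BuLi, Et2O, −78 °C; then 21, −78 °C; then 0.5 M HCl, THF, 0 °C
Reagents that add atoms: water O
Why: Formyl-olefination as in step 9 (1,2-addition of the vinyllithium to the enone carbonyl, then allylic transposition and hydrolysis) should give the dienal, E because the chain carbon avoids the in-plane C2 methyl group (allylic 1,3-strain).

Step 14
Reactants: 23 (2E)-2-[(4S)-4-{[tert-butyl(dimethyl)silyl]oxy}-2,6,6-trimethylcyclohex-2-en-1-ylidene]acetaldehyde; 17 2-(triphenylphosphoranylidene)propanal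
Product: 24 (2E,4E)-4-[(4S)-4-{[tert-butyl(dimethyl)silyl]oxy}-2,6,6-trimethylcyclohex-2-en-1-ylidene]-2-methylbut-2-enal
Conditions: toluene, 80 °C
Reagents that add atoms: none
Why: Wittig reaction of the stabilised formyl ylide should form the C8=C9 bond E, as in step 10.

Step 15
Reactants: 25 1,4-dioxane-2,3-diol; 26 triethyl 3-methyl-4-phosphonocrotonate (2 equiv)
Product: 27 diethyl (2E,4E,6E,8E)-3,8-dimethyldeca-2,4,6,8-tetraenedioate
Conditions: LiOH·H2O, 4 Å molecular sieves, THF, reflux; then I2 (cat.), CH2Cl2, daylight; recrystallisation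
Reagents that add atoms: none
Why: Double Horner–Wadsworth–Emmons olefination of glyoxal, released in the flask from its ethylene glycol adduct, should give the symmetric tetraenedioate with E disubstituted alkenes, and iodine-catalysed equilibration brings the two methyl-bearing alkenes to E.

Step 16
Reactants: 27 diethyl (2E,4E,6E,8E)-3,8-dimethyldeca-2,4,6,8-tetraenedioate
Product: 28 (2E,4E,6E,8E)-3,8-dimethyldeca-2,4,6,8-tetraene-1,10-diol
Conditions: iBu2AlH (4.5 equiv), CH2Cl2, −78 → 0 °C; Rochelle salt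
Reagents that add atoms: none
Why: 1,2-Reduction of both esters by the aluminium hydride should give the bis-allylic diol without touching the tetraene.

Step 17
Reactants: 28 (2E,4E,6E,8E)-3,8-dimethyldeca-2,4,6,8-tetraene-1,10-diol
Product: 30 tetraethyl [(2E,4E,6E,8E)-3,8-dimethyldeca-2,4,6,8-tetraene-1,10-diyl]bis(phosphonate), via dibromide 29 (not isolated)
Conditions: PBr3, pyridine (cat.), Et2O, −20 °C; then P(OEt)3, 90 °C
Reagents that add atoms: triethyl phosphite CCOP(OCC)OCC
Why: SN2 bromination of the allylic alcohols followed by Michaelis–Arbuzov reaction of the crude, labile dibromide should give the bis-phosphonate, attack at the primary termini leaving the tetraene in place.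

Step 18
Reactants: 30 tetraethyl [(2E,4E,6E,8E)-3,8-dimethyldeca-2,4,6,8-tetraene-1,10-diyl]bis(phosphonate) (3 equiv); 24 (2E,4E)-4-[(4S)-4-{[tert-butyl(dimethyl)silyl]oxy}-2,6,6-trimethylcyclohex-2-en-1-ylidene]-2-methylbut-2-enal
Product: 31 diethyl [(2E,4E,6E,8E,10E,12E,14E)-14-[(4S)-4-{[tert-butyl(dimethyl)silyl]oxy}-2,6,6-trimethylcyclohex-2-en-1-ylidene]-3,8,12-trimethyltetradeca-2,4,6,8,10,12-hexaen-1-yl]phosphonate
Conditions: NaN(SiMe3)2 (1 equiv with respect to 24), THF, −78 °C; then 24, −78 → 0 °C; excess 30 recovered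
Reagents that add atoms: none
Why: Horner–Wadsworth–Emmons olefination at one phosphonate terminus (the excess of bis-phosphonate suppresses double reaction) should form the C10=C11 bond E, as usual for allylic phosphonate anions with unsaturated aldehydes.

Step 19
Reactants: 31 diethyl [(2E,4E,6E,8E,10E,12E,14E)-14-[(4S)-4-{[tert-butyl(dimethyl)silyl]oxy}-2,6,6-trimethylcyclohex-2-en-1-ylidene]-3,8,12-trimethyltetradeca-2,4,6,8,10,12-hexaen-1-yl]phosphonate; 18 (2E,4E)-4-[(4R,6S)-4-{[tert-butyl(dimethyl)silyl]oxy}-2,2,6-trimethyl-6-[(triethylsilyl)oxy]cyclohexylidene]-2-methylbut-2-enal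
Product: 32 3,3'-bis-O-(tert-butyldimethylsilyl)-5'-O-(triethylsilyl) ether of the target triol (all-E)
Conditions: NaN(SiMe3)2, THF, −78 °C; then 18, −78 → 0 °C; dark
Reagents that add atoms: none
Why: The second Horner–Wadsworth–Emmons olefination should form the C10'=C11' bond E and complete the C40 retro-polyene; the non-enolisable aldehyde and the silyl ethers tolerate the base.

Step 20
Reactants: 32 3,3'-bis-O-(tert-butyldimethylsilyl)-5'-O-(triethylsilyl) ether of the target triol
Product: 33 (3S,3'R,5'S,6E,6'E)-4,5'-retro-β,β-carotene-3,3',5'-triol (CNP0269135.1)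
Conditions: Bu4NF, AcOH, THF, 0 → 25 °C, dark, argon
Reagents that add atoms: none
Why: Fluoride-mediated desilylation should remove the two secondary tert-butyldimethylsilyl ethers and the tertiary triethylsilyl ether without acid, so the polyene and the tertiary allylic alcohol survive and no stereocentre is touched.

Compound list
1 | (R)-lactic acid ((2R)-2-hydroxypropanoic acid) | C[C@@H](O)C(=O)O | starting material
2 | pivalaldehyde (2,2-dimethylpropanal) | CC(C)(C)C=O | starting material
3 | (2R,5R)-2-tert-butyl-5-methyl-1,3-dioxolan-4-one | C[C@H]1O[C@@H](C(C)(C)C)OC1=O | intermediate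
4 | allyl bromide (3-bromoprop-1-ene) | C=CCBr | starting material
5 | (2R,5S)-2-tert-butyl-5-methyl-5-(prop-2-en-1-yl)-1,3-dioxolan-4-one | C[C@@]1(CC=C)O[C@@H](C(C)(C)C)OC1=O | intermediate
6 | (4S)-4-hydroxy-2,4-dimethylhept-6-en-3-one | C=CC[C@](C)(O)C(=O)C(C)C | intermediate
7 | triethyl{[(4S)-2,4-dimethyl-3-[(trimethylsilyl)oxy]hepta-2,6-dien-4-yl]oxy}silane | C=CC[C@](C)(O[Si](CC)(CC)CC)C(O[Si](C)(C)C)=C(C)C | intermediate
8 | {[(2S)-2-{2,2-dimethyl-1-[(trimethylsilyl)oxy]cyclopropyl}pent-4-en-2-yl]oxy}(triethyl)silane (both cyclopropane epimers) | C=CC[C@](C)(O[Si](CC)(CC)CC)C1(O[Si](C)(C)C)CC1(C)C | intermediate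
9 | 2,2-dimethyl-1-{(2S)-2-[(triethylsilyl)oxy]pent-4-en-2-yl}cyclopropan-1-ol (both C1 epimers) | C=CC[C@](C)(O[Si](CC)(CC)CC)C1(O)CC1(C)C | intermediate
10 | (3S)-3-(1-hydroxy-2,2-dimethylcyclopropyl)-3-[(triethylsilyl)oxy]butanal (both cyclopropane epimers; open form of the lactol) | O=CC[C@](C)(O[Si](CC)(CC)CC)C1(O)CC1(C)C | intermediate
11 | ethyl{(4S)-2,2,4-trimethyl-3,6-dioxo-4-[(triethylsilyl)oxy]hexyl}zinc (zinc homoenolate) | CC[Zn]CC(C)(C)C(=O)[C@@](C)(O[Si](CC)(CC)CC)CC=O | intermediate
12 | (4R,6S)-4-hydroxy-2,2,6-trimethyl-6-[(triethylsilyl)oxy]cyclohexan-1-one | O=C1C(C)(C)C[C@@H](O)C[C@]1(C)O[Si](CC)(CC)CC | intermediate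
13 | (4R,6S)-4-{[tert-butyl(dimethyl)silyl]oxy}-2,2,6-trimethyl-6-[(triethylsilyl)oxy]cyclohexan-1-one | O=C1C(C)(C)C[C@@H](O[Si](C)(C)C(C)(C)C)C[C@]1(C)O[Si](CC)(CC)CC | intermediate
14 | (Z)-1-bromo-2-ethoxyethene | CCO/C=C\Br | starting material
15 | (4R,6S)-4-{[tert-butyl(dimethyl)silyl]oxy}-1-[(Z)-2-ethoxyethenyl]-2,2,6-trimethyl-6-[(triethylsilyl)oxy]cyclohexan-1-ol (C1 epimers) | CCO/C=C\C1(O)C(C)(C)C[C@@H](O[Si](C)(C)C(C)(C)C)C[C@]1(C)O[Si](CC)(CC)CC | intermediate
16 | (2E)-2-[(4R,6S)-4-{[tert-butyl(dimethyl)silyl]oxy}-2,2,6-trimethyl-6-[(triethylsilyl)oxy]cyclohexylidene]acetaldehyde | O=C/C=C1\C(C)(C)C[C@@H](O[Si](C)(C)C(C)(C)C)C[C@]1(C)O[Si](CC)(CC)CC | intermediate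
17 | 2-(triphenylphosphoranylidene)propanal | CC(C=O)=P(c1ccccc1)(c1ccccc1)c1ccccc1 | starting material
18 | (2E,4E)-4-[(4R,6S)-4-{[tert-butyl(dimethyl)silyl]oxy}-2,2,6-trimethyl-6-[(triethylsilyl)oxy]cyclohexylidene]-2-methylbut-2-enal | O=C/C(C)=C/C=C1\C(C)(C)C[C@@H](O[Si](C)(C)C(C)(C)C)C[C@]1(C)O[Si](CC)(CC)CC | intermediate
19 | ketoisophorone (2,6,6-trimethylcyclohex-2-ene-1,4-dione) | CC1=CC(=O)CC(C)(C)C1=O | starting material
20 | (4S)-4-hydroxy-2,6,6-trimethylcyclohex-2-en-1-one | CC1=C[C@@H](O)CC(C)(C)C1=O | intermediate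
21 | (4S)-4-{[tert-butyl(dimethyl)silyl]oxy}-2,6,6-trimethylcyclohex-2-en-1-one | CC1=C[C@@H](O[Si](C)(C)C(C)(C)C)CC(C)(C)C1=O | intermediate
22 | (4S)-4-{[tert-butyl(dimethyl)silyl]oxy}-1-[(Z)-2-ethoxyethenyl]-2,6,6-trimethylcyclohex-2-en-1-ol (C1 epimers) | CCO/C=C\C1(O)C(C)=C[C@@H](O[Si](C)(C)C(C)(C)C)CC1(C)C | intermediate
23 | (2E)-2-[(4S)-4-{[tert-butyl(dimethyl)silyl]oxy}-2,6,6-trimethylcyclohex-2-en-1-ylidene]acetaldehyde | CC1=C[C@@H](O[Si](C)(C)C(C)(C)C)CC(C)(C)\C1=C/C=O | intermediate
24 | (2E,4E)-4-[(4S)-4-{[tert-butyl(dimethyl)silyl]oxy}-2,6,6-trimethylcyclohex-2-en-1-ylidene]-2-methylbut-2-enal | CC1=C[C@@H](O[Si](C)(C)C(C)(C)C)CC(C)(C)\C1=C/C=C(C)/C=O | intermediate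
25 | 1,4-dioxane-2,3-diol (glyoxal–ethylene glycol adduct) | OC1OCCOC1O | starting material
26 | triethyl 3-methyl-4-phosphonocrotonate (ethyl (2E)-4-(diethoxyphosphoryl)-3-methylbut-2-enoate; the commercial reagent holds some 2Z isomer) | CCOC(=O)/C=C(C)/CP(=O)(OCC)OCC | starting material
27 | diethyl (2E,4E,6E,8E)-3,8-dimethyldeca-2,4,6,8-tetraenedioate | CCOC(=O)/C=C(C)/C=C/C=C/C(C)=C/C(=O)OCC | intermediate
28 | (2E,4E,6E,8E)-3,8-dimethyldeca-2,4,6,8-tetraene-1,10-diol | OC/C=C(C)/C=C/C=C/C(C)=C/CO | intermediate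
29 | (2E,4E,6E,8E)-1,10-dibromo-3,8-dimethyldeca-2,4,6,8-tetraene | BrC/C=C(C)/C=C/C=C/C(C)=C/CBr | intermediate
30 | tetraethyl [(2E,4E,6E,8E)-3,8-dimethyldeca-2,4,6,8-tetraene-1,10-diyl]bis(phosphonate) | CCOP(=O)(OCC)C/C=C(C)/C=C/C=C/C(C)=C/CP(=O)(OCC)OCC | intermediate
31 | diethyl [(2E,4E,6E,8E,10E,12E,14E)-14-[(4S)-4-{[tert-butyl(dimethyl)silyl]oxy}-2,6,6-trimethylcyclohex-2-en-1-ylidene]-3,8,12-trimethyltetradeca-2,4,6,8,10,12-hexaen-1-yl]phosphonate | CC1=C[C@@H](O[Si](C)(C)C(C)(C)C)CC(C)(C)\C1=C/C=C(C)/C=C/C=C(C)/C=C/C=C/C(C)=C/CP(=O)(OCC)OCC | intermediate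
32 | 3,3'-bis-O-(tert-butyldimethylsilyl)-5'-O-(triethylsilyl) ether of the target triol (3S,3'R,5'S, all-E) | CC1=C[C@@H](O[Si](C)(C)C(C)(C)C)CC(C)(C)\C1=C/C=C(C)/C=C/C=C(C)/C=C/C=C/C(C)=C/C=C/C(C)=C/C=C1\C(C)(C)C[C@@H](O[Si](C)(C)C(C)(C)C)C[C@]1(C)O[Si](CC)(CC)CC | intermediate
33 | (3S,3'R,5'S,6E,6'E)-4,5'-retro-β,β-carotene-3,3',5'-triol (CNP0269135.1) | CC1=C[C@@H](O)CC(C)(C)\C1=C/C=C(C)/C=C/C=C(C)/C=C/C=C/C(C)=C/C=C/C(C)=C/C=C1\C(C)(C)C[C@@H](O)C[C@]1(C)O | target

Total step count: 20. Longest linear sequence: 12 steps (steps 1–10, then 19 and 20).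

Steps most likely to fail

Step 7 (key step, new method). The zinc homoenolate may fail to add to the aldehyde: it can revert to the cyclopropoxide, be protonated on work-up to the ring-opened ketone, or lose out to ethyl transfer, and the facial choice at C3' may be weaker than the chair model predicts. The fallback uses known chemistry, sets out from 5 and comes back at 12. γ-Selective addition of prenylmagnesium chloride to 5 (THF, −78 °C, acidic work-up) should give (5S)-5-hydroxy-3,3,5-trimethylocta-1,7-dien-4-one F1. Silylation (Et3SiOTf, 2,6-lutidine) gives (5S)-3,3,5-trimethyl-5-[(triethylsilyl)oxy]octa-1,7-dien-4-one F2. Ring-closing metathesis with the second-generation Grubbs catalyst joins the same two carbons as an alkene and gives (6S)-2,2,6-trimethyl-6-[(triethylsilyl)oxy]cyclohex-3-en-1-one F3. Hydroboration with 9-BBN, with boron going to the carbon remote from the gem-dimethyl group on the face opposite the axial silyloxy group and the shielded ketone left alone, followed by NaBO3 oxidation returns to 12.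

Step 9. The 1,2-addition to a ketone flanked by two quaternary carbons may be slow, and the rotamer selection in the ionisation may give poor control of the alkylidene geometry. The fallback sets out from 13 and comes back at 16. Lithium ethoxyacetylide (ethoxyacetylene, n-BuLi, THF, −78 °C), a slimmer nucleophile, gives (4R,6S)-4-{[tert-butyl(dimethyl)silyl]oxy}-1-(ethoxyethynyl)-2,2,6-trimethyl-6-[(triethylsilyl)oxy]cyclohexan-1-ol F4. Meyer–Schuster rearrangement (Sc(OTf)3, EtOH–CH2Cl2) gives the unsaturated ester, from which ethyl (2E)-2-[(4R,6S)-4-{[tert-butyl(dimethyl)silyl]oxy}-2,2,6-trimethyl-6-[(triethylsilyl)oxy]cyclohexylidene]acetate F5 is separated by chromatography at this robust stage. Reduction with iBu2AlH gives (2E)-2-[(4R,6S)-4-{[tert-butyl(dimethyl)silyl]oxy}-2,2,6-trimethyl-6-[(triethylsilyl)oxy]cyclohexylidene]ethan-1-ol F6, and MnO2 oxidation returns to 16.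

Step 5. The zinc carbenoid may not reach the tetrasubstituted enol ether, which is hindered on both sides, or may attack the terminal alkene instead. The fallback sets out from 7 and comes back at 9. MeLi (Et2O, 0 °C) cleaves the silyl enol ether to lithium (4S)-2,4-dimethyl-4-[(triethylsilyl)oxy]hepta-2,6-dien-3-olate F7, and this more electron-rich enolate is cyclopropanated by the samarium carbenoid (SmI2, CH2I2, THF, −78 → 25 °C), which leaves isolated alkenes alone; aqueous work-up gives 9 directly.

Further compounds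
F1 | step 7 | (5S)-5-hydroxy-3,3,5-trimethylocta-1,7-dien-4-one | C=CC[C@](C)(O)C(=O)C(C)(C)C=C
F2 | step 7 | (5S)-3,3,5-trimethyl-5-[(triethylsilyl)oxy]octa-1,7-dien-4-one | C=CC[C@](C)(O[Si](CC)(CC)CC)C(=O)C(C)(C)C=C
F3 | step 7 | (6S)-2,2,6-trimethyl-6-[(triethylsilyl)oxy]cyclohex-3-en-1-one | O=C1C(C)(C)C=CC[C@]1(C)O[Si](CC)(CC)CC
F4 | step 9 | (4R,6S)-4-{[tert-butyl(dimethyl)silyl]oxy}-1-(ethoxyethynyl)-2,2,6-trimethyl-6-[(triethylsilyl)oxy]cyclohexan-1-ol (C1 epimers) | CCOC#CC1(O)C(C)(C)C[C@@H](O[Si](C)(C)C(C)(C)C)C[C@]1(C)O[Si](CC)(CC)CC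
F5 | step 9 | ethyl (2E)-2-[(4R,6S)-4-{[tert-butyl(dimethyl)silyl]oxy}-2,2,6-trimethyl-6-[(triethylsilyl)oxy]cyclohexylidene]acetate | CCOC(=O)/C=C1\C(C)(C)C[C@@H](O[Si](C)(C)C(C)(C)C)C[C@]1(C)O[Si](CC)(CC)CC
F6 | step 9 | (2E)-2-[(4R,6S)-4-{[tert-butyl(dimethyl)silyl]oxy}-2,2,6-trimethyl-6-[(triethylsilyl)oxy]cyclohexylidene]ethan-1-ol | OC/C=C1\C(C)(C)C[C@@H](O[Si](C)(C)C(C)(C)C)C[C@]1(C)O[Si](CC)(CC)CC
F7 | step 5 | lithium (4S)-2,4-dimethyl-4-[(triethylsilyl)oxy]hepta-2,6-dien-3-olate | C=CC[C@](C)(O[Si](CC)(CC)CC)C(O[Li])=C(C)C
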